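Each percent of the starting material charged I count as ending as target or as side product: the last readings of Wednesday's run add up to 100 %. In the flask the starting material, at 0.10 M against 0.105 M of reagent, is the limiting reagent, so what I have to find is how it splits.

the same everywhere: reagent 0.105 M
- Friday's: starting material 0.10 M; free catalyst 1.4 mM; run made earlier
- Wednesday's: starting material 0.10 M; free catalyst 2.2 mM; run made earlier
- Tuesday's: starting material 0.15 M; free catalyst 1 mM; run made earlier
- flask: starting material 0.10 M; free catalyst 1.0 mM; time 8.0 d

| run | time / d | side product / % | target / % | starting material / % |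
|---|---|---|---|---|
| Friday's | 0.417 | 31.3 | 22.4 | 0 |
| Friday's | 1.25 | 54.0 | 39.2 | 0 |
| Friday's | 2.50 | 57.4 | 41.5 | 0.2 |
| Friday's | 4.00 | 58.5 | 42.1 | 0 |
| Friday's | 5.00 | 58.4 | 42.2 | 0 |
| Friday's | 6.00 | 57.6 | 42.5 | 0 |
| Wednesday's | 0.500 | 33.8 | 35.9 | 0 |
| Wednesday's | 0.833 | 42.5 | 45.1 | 0.2 |
| Wednesday's | 1.25 | 46.5 | 49.1 | 0 |
| Wednesday's | 2.50 | 47.4 | 51.9 | 0.1 |
| Wednesday's | 4.00 | 48.3 | 51.6 | 0.4 |
| Wednesday's | 6.00 | 48.1 | 51.9 | 0 |
| Tuesday's | 0.500 | 35.3 | 15.6 | 0.8 |
| Tuesday's | 1.04 | 56.9 | 25.6 | 0 |
| Tuesday's | 1.67 | 65.2 | 29.2 | 0 |
| Tuesday's | 3.00 | 68.2 | 30.9 | 0 |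
| Tuesday's | 6.00 | 68.6 | 31.0 | 0 |

(standard deviation of a reading: 0.3 percentage points)

- ratio of side product to target at 2.0 h
- ratio of side product to target at 20 h
- ratio of side product to target at 8.0 d

- steps under discussion: starting material + free catalyst -> free catalyst + open intermediate; free catalyst + open intermediate <-> catalyst intermediate; reagent + catalyst intermediate -> free catalyst + target; open intermediate -> side product

I take the settings in turn. By hand, I expect more free catalyst to favour the target: the listed steps take the open intermediate to target by way of the catalyst intermediate, and to side product without the catalyst. It does: going from Friday's run to Wednesday's, the last ratio falls from 1.36 to 0.927.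

I expect reagent to act the same way. It falls as target forms, so I estimate its mean over a run as the charge minus half the target made. That gives 0.0837 M on Friday and 0.0790 M on Wednesday.

I therefore carry the split product, the last side-to-target ratio times the catalyst charged times the mean reagent. Friday's run gives 1.59 × 10⁻⁴ M^2 and Wednesday's 1.61 × 10⁻⁴ M^2, and I use their mean, 1.60 × 10⁻⁴ M^2.

More starting material should matter through the reagent it uses, but Tuesday's run reads 1.81 × 10⁻⁴ M^2, which is higher. I leave it out, as the flask has Friday's charge of starting material.

Longer time should add little: Tuesday's target reads 30.9 % at 3.00 d and 31.0 % at 6.00 d.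

For the flask, Friday's mean reagent gives a ratio of 1.91, hence target 0.0344 M and mean reagent 0.0878 M. My end ratio is then 1.82.

The forecast says 2.4 at 2.0 h, 1.95 at 20 h and 1.92 at 8.0 d, and its end figure stands above mine. For the early time it holds that the “target lags because a few tenths of a mM sits in the catalyst intermediate”.

The flask gives 1.71, 1.91 and 1.85, so the forecast's early ratio stands above the result. By 0.800 d the flask's starting material was down to 0.0146 %, while 24.9 % stood as open intermediate and 18.9 % of the catalyst as catalyst intermediate. By 4.00 d the flask's open intermediate was down to 0.0321 %, with side product at 64.9 % and target at 35.0 %.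

    starting material + free catalyst → free catalyst + open intermediate (k = 0.180 M⁻¹ s⁻¹)
    free catalyst + open intermediate ⇌ catalyst intermediate (K = 13.0 M⁻¹, k = 0.0360 M⁻¹ s⁻¹)
    reagent + catalyst intermediate → free catalyst + target (k = 0.0140 M⁻¹ s⁻¹)
    open intermediate → side product (k = 1.50 × 10⁻⁵ s⁻¹)

For the neighbour with 0.0040 M of free catalyst, the split product with Friday's mean reagent first gives a ratio of 0.478, then target 0.0677 M and an end ratio of 0.562. That neighbour computes to 0.560 at 8.0 d.

All runs are calculated with made-up constants, and the scatter is random.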